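All runs were computed with made-up constants.

If we want to know what stands after 15 d in the flask charged with 0.50 M of starting material, we look first at the two earlier runs, which differ in their charge.

the same everywhere: gas phase 52 mM (held)

| run | starting material | remark | time |
|---|---|---|---|
| east | 0.25 M | run made earlier |  |
| north-east | 0.38 M | run made earlier |  |
| flask | 0.50 M |  | 15 d |

- east (time / d: starting material / %, target / %, side product / %): 2.08: 9.6, 86.5, 3.6; 5.00: 0, 92.8, 4.4; 10.0: 1.3, 94.3, 6.7; 15.0: 0, 96.8, 5.8
- north-east (time / d: starting material / %, target / %, side product / %): 2.08: 8.5, 85.3, 4.8; 5.00: 1.1, 94.2, 5.5; 10.0: 1.0, 94.9, 4.9; 15.0: 0, 95.0, 5.0

(scatter of a reading: 1 percentage point)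

- at 15 d, what has stopped the reaction, if anything has (all of the starting material has reacted / forward and back rates have come level / it is still moving)
- part of the starting material gone at 15 d
- the target standing at 15 d, as a percentage of the starting material charged
- the side product standing at 15 d, as a percentage of the starting material charged

- at the start none of the gas phase is in solution
- the reaction counts as stopped when no species that holds the starting material changes by six tenths of a point or more over the second half of the time

The east run at 0.25 M and the north-east run at 0.38 M fall alike, with 9.6% and 8.5% of the starting material standing at 2.08 d. Read as a plain decay, the east run gives a half-life of 0.615 d. Because that is shorter than the 15.0 d of the runs, both runs end with their starting material within scatter of zero. The side readings at the end are 5.8% and 5.0%, with a scatter of 1 percentage point, so we pool the runs. We call the pooled ratio the split, the side product standing per target standing at the end of the two runs (the selectivity in plain form): 0.0563.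

For the flask we take the same half-life, which makes 15 d about 24.4 half-lives, and the same split. Our reckoning then gives target 94.7% and side product 5.33%.

The forecast says all of the starting material has reacted, with 99.7% gone, target 94.5% and side product 5.3%, the side product standing “with no clear concentration trend”. Its target and ours differ by 0.20 points.

The flask gives all of the starting material has reacted, with 100% gone, target 94.1% and side product 5.89%, a split of 0.0626.

    gas phase ⇌ dissolved gas, rate k1*(csat - [dissolved gas]) (kL = 0.740 /h)
    starting material → side product (k = 0.00240 /h)
    starting material + dissolved gas → target (k = 1.30 /M/h)
    dissolved gas → decomposed reagent (k = 0.200 /h)

At 1.50 d the flask holds 0.0350 M of dissolved gas, which gives starting material a half-life of 0.634 d by the target step against 12.0 d by the side step, a ratio of 18.9. The starting material in the flask falls under a fiftieth of its charge by 3.45 d, inside the 15 d, and the forecast's ending holds. In the neighbour flask at 1.2 M, our split of 0.0563 gives side product 5.33% and target 94.7%. The computed neighbour flask has side product 7.72% and target 92.3%, a split of 0.0836, with 0% of its starting material left.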